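## Retrosynthetic overview

1. Target 9 ⇒ cut the C13–O9 bond: the spiro-oxolane and the 2,3-dihydrofuran go back to the furan and 9α-OH of 20-acetoxymarrubiin 8. Forward, this is a photochemical cobalt-hydride dearomative hydroalkoxylation that sets C13.
2. 8 ⇒ cut the C20–O bond back to the C10 methyl: 6β-alkoxy radical, 1,5-hydrogen shift, nitrite photolysis under O2, on lactone-opened marrubiin (nitrate 6, then acetate).
3. Nitrite 4 ⇒ methyl marrubiinate 3 ⇒ marrubiin 1, which supplies C4, C5, C6, C8, C9 and C10.
4. Ring order: rings A and B and the furan come with 1. The 19,6β-lactone is opened (step 1) and re-closed (step 3). The spiro-oxolane is closed last (step 5), in the same step that turns the furan into the dihydrofuran.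

Assumption: marrubiin, the main labdane of white horehound (commercial, and extractable on multigram scale), is accepted as the purchasable chiral starting material.

## Route

Step 1
Reactants: 1 marrubiin (15,16-epoxy-9α-hydroxylabda-13(16),14-dien-19,6β-olide)
Product: 3 methyl marrubiinate (methyl 6β,9α-dihydroxy-15,16-epoxylabda-13(16),14-dien-19-oate), via potassium marrubiinate 2 (not isolated)
Conditions: KOH (1.1 equiv), MeOH/H2O, reflux; evaporate; MeI, DMF, rt
Reagents that add atoms: potassium hydroxide, [K+].[OH-]; iodomethane, CI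
Why: Hydroxide saponifies the γ-lactone irreversibly and SN2 O-methylation of the carboxylate locks the ring-opened hydroxy ester, exposing the axial 6β-OH; no stereocentre is touched (C4, C5, C6, C8, C9 and C10 all come from 1).

Step 2
Reactants: 3 methyl marrubiinate
Product: 4 methyl 9α-hydroxy-6β-(nitrosooxy)-15,16-epoxylabda-13(16),14-dien-19-oate (the 6β-nitrite)
Conditions: t-BuONO (10 equiv), CH2Cl2, rt, dark; evaporate
Reagents that add atoms: tert-butyl nitrite, CC(C)(C)ON=O
Why: Nitrosyl exchange (trans-nitrosation) from a tertiary to a secondary alkyl nitrite is favourable and is driven by evaporation; the neutral medium spares the furan and the very hindered tertiary 9α-OH, and O–N bond formation leaves C6 unchanged.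

Step 3
Reactants: 4 the 6β-nitrite
Product: 6 20-nitrooxymarrubiin (15,16-epoxy-9α-hydroxy-20-nitrooxylabda-13(16),14-dien-19,6β-olide), via nitrate hydroxy ester 5 (not isolated)
Conditions: hν (365 nm), O2 (1 atm), NaHCO3, PhCF3, 10 °C; filter; PPTS (10 mol%), 60 °C
Reagents that add atoms: dioxygen, O=O
Why: Barton nitrite photolysis run under oxygen: O–NO homolysis gives the 6β-alkoxy radical, which abstracts hydrogen from the 1,3-diaxial C20 methyl (1,5-hydrogen shift; the 4β position carries no C–H), the C20 radical is trapped by O2 and then NO to give the nitrate, and acid-catalysed lactonisation of the regenerated 6β-OH onto the C19 ester re-closes the 19,6β-lactone while C20 is masked; no stereocentre changes.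

Step 4
Reactants: 6 20-nitrooxymarrubiin
Product: 8 20-acetoxymarrubiin (20-acetoxy-15,16-epoxy-9α-hydroxylabda-13(16),14-dien-19,6β-olide), via 20-hydroxymarrubiin 7 (not isolated)
Conditions: Zn, AcOH, THF, rt; filter, evaporate; Ac2O, pyridine, DMAP (cat.), 0 °C to rt
Reagents that add atoms: acetic anhydride, CC(=O)OC(C)=O
Why: Zinc in acetic acid cleaves the O–NO2 bond reductively to the primary alcohol, which is then acylated (DMAP nucleophilic catalysis) while the tertiary 9α-OH is too hindered to react; no stereocentre is involved.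

Step 5
Reactants: 8 20-acetoxymarrubiin
Product: 9 (13R)-20-acetoxy-9α,13:15,16-diepoxylabd-14-en-19,6β-olide (target, CNP0218619.1)
Conditions: Co(salen) (C16H14CoN2O2, 5 mol%), N-phenylbenzo[b]phenothiazine (5 mol%), 2,4,6-collidinium triflate (20 mol%), 2,4,6-collidine (20 mol%), CH2Cl2, blue LEDs (440 nm), 0 °C
Reagents that add atoms: none
Why: Proposed new method: dearomative Markovnikov hydroalkoxylation of a furan by cobalt-hydride hydrogen-atom transfer and radical-polar crossover — the photoreduced, protonated Co(salen) (a trivalent cobalt hydride) delivers H to the furan α-carbon C16 next to the alkyl branch, the oxygen-stabilised allyl radical (C13/C15) is oxidised by the photocatalyst radical cation to the 2H-furanium cation that also links premarrubiin-type ethers and marrubiin-type furans thermally, and the 9α-OH captures it 5-exo at C13 (the only ring size within reach) while the proton returns to collidine; the ground-state medium is only a weak collidine/collidinium buffer, so the non-aromatic spiro enol ether is a kinetic product that does not relax to the furan, and a cation that loses H16 instead merely regenerates 8; C13 is set by the substrate (the sp3 C16H2 arm takes the flank of the freely rotating C8 methyl and the flat C14 the flank of the rigid C1 methylene, giving 13R); the closest known reaction is cobalt-hydride hydrogen-atom-transfer hydroalkoxylation of unactivated alkenes with alcohols (silane/oxidant version and the redox-neutral photoredox/cobalt/Brønsted-acid version), not yet shown on a furan C=C.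

## Compound list

1 | marrubiin | C[C@@]12CCC[C@]3(C)C(=O)O[C@H](C[C@@H](C)[C@]1(O)CCc1ccoc1)[C@H]23 | starting material
2 | potassium marrubiinate | C[C@]12CCC[C@](C)(C(=O)[O-])[C@@H]1[C@H](O)C[C@@H](C)[C@]2(O)CCc1ccoc1.[K+] | intermediate
3 | methyl marrubiinate | C[C@]12CCC[C@](C)(C(=O)OC)[C@@H]1[C@H](O)C[C@@H](C)[C@]2(O)CCc1ccoc1 | intermediate
4 | methyl 9α-hydroxy-6β-(nitrosooxy)-15,16-epoxylabda-13(16),14-dien-19-oate | C[C@]12CCC[C@](C)(C(=O)OC)[C@@H]1[C@H](ON=O)C[C@@H](C)[C@]2(O)CCc1ccoc1 | intermediate
5 | methyl 6β,9α-dihydroxy-20-nitrooxy-15,16-epoxylabda-13(16),14-dien-19-oate (nitrate hydroxy ester) | O=[N+]([O-])OC[C@]12CCC[C@](C)(C(=O)OC)[C@@H]1[C@H](O)C[C@@H](C)[C@]2(O)CCc1ccoc1 | intermediate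
6 | 20-nitrooxymarrubiin | O=[N+]([O-])OC[C@@]12CCC[C@]3(C)C(=O)O[C@H](C[C@@H](C)[C@]1(O)CCc1ccoc1)[C@H]23 | intermediate
7 | 20-hydroxymarrubiin | OC[C@@]12CCC[C@]3(C)C(=O)O[C@H](C[C@@H](C)[C@]1(O)CCc1ccoc1)[C@H]23 | intermediate
8 | 20-acetoxymarrubiin | CC(=O)OC[C@@]12CCC[C@]3(C)C(=O)O[C@H](C[C@@H](C)[C@]1(O)CCc1ccoc1)[C@H]23 | intermediate
9 | (13R)-20-acetoxy-9α,13:15,16-diepoxylabd-14-en-19,6β-olide | CC(=O)OC[C@@]12CCC[C@]3(C)C(=O)O[C@H](C[C@@H](C)[C@]14CC[C@]1(C=COC1)O4)[C@H]23 | target

## Step count and risks

Total steps: 5. Longest linear sequence: 5 (fully linear from 1).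

**Step 5 (the proposed new reaction).** It can fail in four ways:
- the cobalt hydride may not transfer hydrogen to the furan;
- hydrogen may go to C15 instead of C16;
- the buffer acid may slowly re-open 9 to 8;
- the C13 selectivity is expected to be only moderate, because the C1 methylene and the C8 methyl flank the new ring almost symmetrically. The minor 13-epimer would be separated on base-washed silica and returned to 8 with PPTS in warm toluene for recycling.

The fallback uses known chemistry, sets out from 8 and comes back at 9. Dye-sensitised photo-oxygenation of the 3-alkylfuran with a hindered base (O2, rose bengal, i-Pr2NEt, CH2Cl2, −78 °C, visible light) gives the 16-hydroxy-15,16-butenolide F7. NaBH4 (EtOH, 0 °C, then dilute acid) reduces it to the β-substituted butenolide F8. Catalytic DBU (CH2Cl2, rt) closes the 9α-OH onto C13 by intramolecular oxa-Michael addition to give the 9α,13-epoxy spiro-lactone F9; C13 is under thermodynamic control and epimers are separated. Disiamylborane (THF, 0 °C) reduces only the unhindered C15 lactone, in the presence of the acetate and the neopentyl 19,6β-lactone, to the 15-lactol F10. MsCl/Et3N (CH2Cl2, −20 °C to rt) forms the lactol mesylate F11, which eliminates in the flask to the C14=C15 enol ether 9.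

**Step 3 (nitrite photolysis under O2 next to a furan).** Nitrogen oxides formed from NO and O2 may attack the furan or nitrosate the 9α-OH, and the nitrate yield may be low.

The fallback sets out from 4 and comes back at 7, which is acetylated as in the second stage of step 4. Irradiating 4 under argon (365 nm, PhCF3), the classical Barton reaction, gives the 20-nitroso hydroxy ester F1 by NO recombination at C20. Warming in i-PrOH tautomerises it to the 20-oxime hydroxy ester F2. PPTS (PhCF3, 60 °C) lactonises this to marrubiin 20-oxime F3. Exchange with glyoxylic acid (aqueous AcOH/NaOAc, THF) frees the aldehyde 20-oxomarrubiin F4. NaBH4 (MeOH, 0 °C) reduces it to 7.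

**Step 4 (nitrate cleavage and acetylation).** The free hydroxy lactone 7 may move its lactone from O6 to O20 under the basic acylation, giving the 6-acetate of the 19,20-lactone.

The fallback changes the order so that C20 is acetylated before the lactone exists; it sets out from 5 (isolated by leaving out the PPTS stage of step 3) and comes back at 8. Zn/AcOH (THF, rt) gives the 6β,9α,20-triol methyl ester F5. Ac2O (1.1 equiv) in pyridine at 0 °C without DMAP acetylates only the primary C20 hydroxyl, giving the 20-acetoxy hydroxy ester F6. PPTS (PhCF3, 60 °C) closes the 19,6β-lactone to 8.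

## Further compounds

F1 | step 3 | methyl 6β,9α-dihydroxy-20-nitroso-15,16-epoxylabda-13(16),14-dien-19-oate | O=NC[C@]12CCC[C@](C)(C(=O)OC)[C@@H]1[C@H](O)C[C@@H](C)[C@]2(O)CCc1ccoc1
F2 | step 3 | methyl 6β,9α-dihydroxy-20-(hydroxyimino)-15,16-epoxylabda-13(16),14-dien-19-oate (E-oxime) | O/N=C/[C@]12CCC[C@](C)(C(=O)OC)[C@@H]1[C@H](O)C[C@@H](C)[C@]2(O)CCc1ccoc1
F3 | step 3 | marrubiin 20-oxime (20-(hydroxyimino)-15,16-epoxy-9α-hydroxylabda-13(16),14-dien-19,6β-olide) | O/N=C/[C@@]12CCC[C@]3(C)C(=O)O[C@H](C[C@@H](C)[C@]1(O)CCc1ccoc1)[C@H]23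
F4 | step 3 | 20-oxomarrubiin | O=C[C@@]12CCC[C@]3(C)C(=O)O[C@H](C[C@@H](C)[C@]1(O)CCc1ccoc1)[C@H]23
F5 | step 4 | methyl 6β,9α,20-trihydroxy-15,16-epoxylabda-13(16),14-dien-19-oate | OC[C@]12CCC[C@](C)(C(=O)OC)[C@@H]1[C@H](O)C[C@@H](C)[C@]2(O)CCc1ccoc1
F6 | step 4 | methyl 20-acetoxy-6β,9α-dihydroxy-15,16-epoxylabda-13(16),14-dien-19-oate | CC(=O)OC[C@]12CCC[C@](C)(C(=O)OC)[C@@H]1[C@H](O)C[C@@H](C)[C@]2(O)CCc1ccoc1
F7 | step 5 | 20-acetoxy-9α,16-dihydroxylabd-13-ene-19,6β:15,16-diolide (γ-hydroxybutenolide) | CC(=O)OC[C@@]12CCC[C@]3(C)C(=O)O[C@H](C[C@@H](C)[C@]1(O)CCC1=CC(=O)OC1O)[C@H]23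
F8 | step 5 | 20-acetoxy-9α-hydroxylabd-13-ene-19,6β:15,16-diolide (butenolide) | CC(=O)OC[C@@]12CCC[C@]3(C)C(=O)O[C@H](C[C@@H](C)[C@]1(O)CCC1=CC(=O)OC1)[C@H]23
F9 | step 5 | 20-acetoxy-9α,13-epoxylabdane-19,6β:15,16-diolide (spiro-lactone) | CC(=O)OC[C@@]12CCC[C@]3(C)C(=O)O[C@H](C[C@@H](C)[C@]14CC[C@]1(CC(=O)OC1)O4)[C@H]23
F10 | step 5 | 20-acetoxy-9α,13:15,16-diepoxy-15-hydroxylabdan-19,6β-olide (lactol) | CC(=O)OC[C@@]12CCC[C@]3(C)C(=O)O[C@H](C[C@@H](C)[C@]14CC[C@]1(CC(O)OC1)O4)[C@H]23
F11 | step 5 | 20-acetoxy-9α,13:15,16-diepoxy-15-(methanesulfonyloxy)labdan-19,6β-olide (lactol mesylate) | CC(=O)OC[C@@]12CCC[C@]3(C)C(=O)O[C@H](C[C@@H](C)[C@]14CC[C@]1(CC(OS(C)(=O)=O)OC1)O4)[C@H]23
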